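Its constants are made up.

I started with the catalyst.

    starting material + free catalyst ⇌ catalyst intermediate A (K1 = 300 M⁻¹, k1 = 3.00 M⁻¹ s⁻¹)
    reagent + catalyst intermediate A → catalyst intermediate B (k2 = 7.84 M⁻¹ s⁻¹)
    catalyst intermediate B ⇌ catalyst intermediate C (K3 = 0.389, k3 = 5.72 s⁻¹)
    catalyst intermediate C → free catalyst + target (k4 = 1.81 s⁻¹)
    reagent + target → over-reaction product (k5 = 0.00181 M⁻¹ s⁻¹)
    catalyst intermediate C → spent catalyst (k6 = 3.03 × 10⁻⁴ s⁻¹)

| flask | starting material | reagent | free catalyst | time | remark |
|---|---|---|---|---|---|
| north | 0.10 M (fed, over 40.0 min) | 0.0900 M | 0.10 mM | 50 min | a stirred flask in which starting material is dosed at a steady rate over 40.0 min without added volume, worked up at 50 min |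
| south-west | 0.10 M | 0.0900 M | 0.10 mM |  | one stirred flow tank at steady state, fed with the mixture as stated, mean residence time 50 min |
| south | 0.10 M | 0.0900 M | 0.10 mM | 50 min | everything together in a closed stirred flask, run for 50 min |
| west | 0.10 M | 0.0900 M (fed, over 40.0 min) | 0.10 mM | 50 min | all but reagent at the start; reagent goes in evenly over 40.0 min, the run ends at 50 min |

- the stated concentrations are those of everything mixed, before any reaction; amounts are the same in each set-up
- the feed brings no volume worth counting
- run time (north): 50 min

- the set-up with the highest amount of target at the outlet or at the end, in percent of the starting material put in ("none" if the first two lie within 2 percentage points) (north / south-west / south / west / none)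
- amount of target at the outlet or at the end, in percent of the starting material put in, north
- amount of target at the outlet or at the end, in percent of the starting material put in, south-west
- amount of target at the outlet or at the end, in percent of the starting material put in, south
- amount of target at the outlet or at the end, in percent of the starting material put in, west

I turned the question round. One way for a dosed flask or the tank to overtake the closed flask south was a run long enough for the catalyst to bring the reagent near its end, so that lower concentrations cost little in the end. I therefore asked how long south needed.

I took one trip of a catalyst round the cycle as a sum of waits. It waited 3.33 s as free catalyst for starting material at its charge and 1.42 s as intermediate A for reagent. It spent 2.15 s in the pair of intermediates B and C, with the returns from C to B counted. The trip came to 6.90 s, and half of it passed as free catalyst at the charge. I dropped the back step of intermediate A, since its 0.0100 s⁻¹ was far smaller than the 0.706 s⁻¹ forward at the reagent's charge.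

The rate of turning is catalyst divided by this sum, and the sum depends on the amount turned, so it integrates in closed form. Each concentration wait gives the logarithm of charge over remainder, divided by its rate constant. The pair wait gives its value times the amount turned, and the total is divided by the catalyst charge. I counted no over-reaction and no spent catalyst.

Followed in south until reagent stood at 0.00900 M, this gave 170 min, the time needed to bring the reagent near its end. That is longer than the run of 50 min, so I expected the rate to rank the set-ups, with south ahead. The same sum gave 49.8 min for 0.0368 M turned through in south. That is 36.8% of the starting material, a reckoning of turnover that counts no over-reaction, so I did not take it as the amount of target.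

The forecast named south, with 28.7% there, 24.7% for west, 24.3% for south-west and 21.5% for north. Its ground was that “dosing either feed or back-mixing just lowers the concentrations and so the rate”.

South led with 29.7%, ahead of 25.2% in west, 23.4% in south-west and 22.0% in north, in a run of 50 min that fell well short of the time needed of 170 min. Left to 500 min, which is longer than that time, the three flasks stood level, with north at 56.6%, west at 57.4% and south at 56.9%.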